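The depside is disconnected at the ester between the C4' oxygen of ring B and the C1 carbonyl of ring A, and the plan rests on how ring B is made. Its contiguous C6'-propyl, C1'-carboxyl and C2'-methoxy array is exploited: a triisopropylsilyl-protected 3-fluoro-5-methoxyphenol is deprotonated at the carbon flanked by fluorine and methoxy, eliminates lithium fluoride to the C1'–C6' aryne, adds propyllithium at C6' and is carboxylated at C1', so both new ring B carbon–carbon bonds form in one flask. The ring A acid is drawn from olivetol by formylation, methylation, benzylation and oxidation; esterification and one hydrogenolysis complete the synthesis.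

Key step: step 3

Assumption: ring A is numbered C1–C6 from the carbon bearing the ester carbonyl, ring B C1'–C6' from the carbon bearing the free carboxyl; propyllithium is taken to be prepared and titrated in-house.

Step 1
Reactants: 1 3-fluoro-5-methoxyphenol; 2 chlorotriisopropylsilane
Product: 3 (3-fluoro-5-methoxyphenoxy)triisopropylsilane
Conditions: imidazole, DMF, rt
Reagents that add atoms: none
Why: Imidazole-mediated O-silylation of a phenol is reliable, and the triisopropylsilyl ether is chosen because it resists alkyllithiums, does not coordinate lithium and shields both of its ortho C–H bonds.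

Step 2
Reactants: 4 1-chloropropane
Product: 5 propyllithium
Conditions: Li metal (about 1% Na, 2.2 equiv), pentane, reflux, Ar; filter, titrate
Reagents that add atoms: lithium metal, [Li]
Why: Direct reductive metalation of a primary alkyl chloride with lithium metal in a hydrocarbon is the standard preparation of n-alkyllithiums and keeps Wurtz coupling low.

Step 3
Reactants: 3 (3-fluoro-5-methoxyphenoxy)triisopropylsilane; 5 propyllithium; 6 carbon dioxide
Product: 11 2-methoxy-6-propyl-4-(triisopropylsilyloxy)benzoic acid, via ortho-fluoroaryllithium 7 (not isolated), via 3-methoxy-5-(triisopropylsilyloxy)benzyne 8 (not isolated), via 2-methoxy-6-propylaryllithium 9 (not isolated), via lithium carboxylate 10 (not isolated)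
Conditions: 5 (3.2 equiv), THF/pentane, −78 °C, 1 h; warm to −10 °C over 2 h; recool to −78 °C, dry CO2 (excess), then rt; cold 1 M HCl work-up
Reagents that add atoms: none
Why: The first equivalent of 5 removes the proton on the carbon flanked by fluorine and methoxy (directed ortho-metalation at the most acidic C–H, the only one not screened by the silyl ether) to give 7, which on warming undergoes β-elimination of lithium fluoride to aryne 8, whose strained bond joins the future C1' and C6'. A second equivalent of 5 adds to C6', the aryne carbon remote from the methoxy group, so that the carbanion of 9 sits at C1' beside oxygen, where it is stabilised inductively and by O–Li coordination, and carbon dioxide then carboxylates C1' to give 10 and, on acidification, 11. The closest known reaction type is the generation of 3-methoxybenzyne from a 3-haloanisole with excess alkyllithium, followed by meta-selective carbolithiation and electrophilic trapping to 6-alkyl-2-methoxybenzoic acids. No ring is closed and no stereocentre is formed. The step needs metalation beside the methoxy group and not beside the silyloxy group, which the bulk and non-coordinating character of the triisopropylsilyl ether should secure, and it needs addition at the distal aryne carbon, which the inductive polarisation of the aryne by the neighbouring methoxy group should secure. The excess of 5 is meant to outcompete addition of 7 or 9 to the aryne and is consumed in the quench.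

Step 4
Reactants: 11 2-methoxy-6-propyl-4-(triisopropylsilyloxy)benzoic acid
Product: 12 benzyl 2-methoxy-6-propyl-4-(triisopropylsilyloxy)benzoate
Conditions: BnBr (1.2 equiv), KHCO3 (1.5 equiv), DMF, rt
Reagents that add atoms: benzyl bromide, BrCc1ccccc1
Why: SN2 O-alkylation of the carboxylate (benzyl ester formation) does not require access to the hindered carbonyl carbon, and hydrogencarbonate is too weak a base to cleave the aryl silyl ether.

Step 5
Reactants: 12 benzyl 2-methoxy-6-propyl-4-(triisopropylsilyloxy)benzoate
Product: 13 benzyl 4-hydroxy-2-methoxy-6-propylbenzoate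
Conditions: n-Bu4NF (1.1 equiv), AcOH (1.1 equiv), THF, 0 °C
Reagents that add atoms: none
Why: Fluoride-mediated desilylation of an aryl silyl ether is fast and, buffered with acetic acid, should leave the benzyl ester and the methyl ether untouched.

Step 6
Reactants: 14 olivetol (5-pentylbenzene-1,3-diol)
Product: 16 2,4-dihydroxy-6-pentylbenzaldehyde, via aryl iminium chloride 15 (not isolated)
Conditions: POCl3 (1.2 equiv), DMF, 0 °C to rt; then H2O, 50 °C
Reagents that add atoms: N,N-dimethylformamide, CN(C)C=O; water, O
Why: Vilsmeier–Haack formylation of the resorcinol should attack the position ortho to one hydroxyl and para to the other (next to the pentyl chain) in preference to the doubly ortho position between the hydroxyls, and hydrolysis of iminium salt 15 releases the aldehyde.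

Step 7
Reactants: 16 2,4-dihydroxy-6-pentylbenzaldehyde
Product: 17 2-hydroxy-4-methoxy-6-pentylbenzaldehyde
Conditions: MeI (1.1 equiv), K2CO3 (1.1 equiv), acetone, rt
Reagents that add atoms: iodomethane, CI
Why: Williamson etherification with one equivalent of base should alkylate the more acidic, unhindered C4 hydroxyl, because the C2 hydroxyl is held in a hydrogen bond to the formyl oxygen.

Step 8
Reactants: 17 2-hydroxy-4-methoxy-6-pentylbenzaldehyde
Product: 18 2-(benzyloxy)-4-methoxy-6-pentylbenzaldehyde
Conditions: BnBr (1.3 equiv), K2CO3 (2 equiv), DMF, 60 °C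
Reagents that add atoms: benzyl bromide, BrCc1ccccc1
Why: Williamson benzylation in a polar aprotic solvent with heating overcomes the hydrogen bond and caps the C2 phenol as an ether that hydrogenolysis removes at the end.

Step 9
Reactants: 18 2-(benzyloxy)-4-methoxy-6-pentylbenzaldehyde
Product: 19 2-(benzyloxy)-4-methoxy-6-pentylbenzoic acid
Conditions: NaClO2, NaH2PO4, 2-methyl-2-butene (excess), t-BuOH/THF/H2O, rt
Reagents that add atoms: sodium chlorite, [Na+].[O-]Cl=O
Why: Pinnick oxidation converts the hindered, electron-rich aldehyde into the acid under buffered conditions, with 2-methyl-2-butene scavenging hypochlorous acid so that the activated ring is not chlorinated.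

Step 10
Reactants: 19 2-(benzyloxy)-4-methoxy-6-pentylbenzoic acid; 13 benzyl 4-hydroxy-2-methoxy-6-propylbenzoate
Product: 21 benzyl 4-{[2-(benzyloxy)-4-methoxy-6-pentylbenzoyl]oxy}-2-methoxy-6-propylbenzoate, via mixed trifluoroacetic anhydride 20 (not isolated)
Conditions: (CF3CO)2O, toluene, 0 °C to rt
Reagents that add atoms: none
Why: Trifluoroacetic anhydride-mediated esterification runs through mixed anhydride 20 and an acylium-like species stabilised by the two ring A alkoxy groups, so acyl transfer to the single free phenol of 13 should not be blocked by the two ortho substituents.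

Step 11
Reactants: 21 benzyl 4-{[2-(benzyloxy)-4-methoxy-6-pentylbenzoyl]oxy}-2-methoxy-6-propylbenzoate
Product: 22 4-[(2-hydroxy-4-methoxy-6-pentylbenzoyl)oxy]-2-methoxy-6-propylbenzoic acid
Conditions: H2 (1 atm), 10% Pd/C, EtOAc, rt
Reagents that add atoms: none
Why: Catalytic hydrogenolysis over Pd/C cleaves the benzyl ether and the benzyl ester in one neutral operation that should leave the base-sensitive aryl ester link, the methyl ethers and both arenes intact.

Compound list
1 | 3-fluoro-5-methoxyphenol | COc1cc(O)cc(F)c1 | starting material
2 | chlorotriisopropylsilane | CC(C)[Si](Cl)(C(C)C)C(C)C | starting material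
3 | (3-fluoro-5-methoxyphenoxy)triisopropylsilane | COc1cc(F)cc(O[Si](C(C)C)(C(C)C)C(C)C)c1 | intermediate
4 | 1-chloropropane | CCCCl | starting material
5 | propyllithium | [Li]CCC | intermediate
6 | carbon dioxide | O=C=O | starting material
7 | [2-fluoro-6-methoxy-4-(triisopropylsilyloxy)phenyl]lithium | COc1cc(O[Si](C(C)C)(C(C)C)C(C)C)cc(F)c1[Li] | intermediate
8 | 3-methoxy-5-(triisopropylsilyloxy)benzyne | COC1=CC(O[Si](C(C)C)(C(C)C)C(C)C)=CC#C1 | intermediate
9 | [2-methoxy-6-propyl-4-(triisopropylsilyloxy)phenyl]lithium | CCCc1cc(O[Si](C(C)C)(C(C)C)C(C)C)cc(OC)c1[Li] | intermediate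
10 | lithium 2-methoxy-6-propyl-4-(triisopropylsilyloxy)benzoate | CCCc1cc(O[Si](C(C)C)(C(C)C)C(C)C)cc(OC)c1C(=O)[O-].[Li+] | intermediate
11 | 2-methoxy-6-propyl-4-(triisopropylsilyloxy)benzoic acid | CCCc1cc(O[Si](C(C)C)(C(C)C)C(C)C)cc(OC)c1C(=O)O | intermediate
12 | benzyl 2-methoxy-6-propyl-4-(triisopropylsilyloxy)benzoate | CCCc1cc(O[Si](C(C)C)(C(C)C)C(C)C)cc(OC)c1C(=O)OCc1ccccc1 | intermediate
13 | benzyl 4-hydroxy-2-methoxy-6-propylbenzoate | CCCc1cc(O)cc(OC)c1C(=O)OCc1ccccc1 | intermediate
14 | olivetol (5-pentylbenzene-1,3-diol) | CCCCCc1cc(O)cc(O)c1 | starting material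
15 | N-[(2,4-dihydroxy-6-pentylphenyl)methylidene]-N-methylmethanaminium chloride | CCCCCc1cc(O)cc(O)c1C=[N+](C)C.[Cl-] | intermediate
16 | 2,4-dihydroxy-6-pentylbenzaldehyde | CCCCCc1cc(O)cc(O)c1C=O | intermediate
17 | 2-hydroxy-4-methoxy-6-pentylbenzaldehyde | CCCCCc1cc(OC)cc(O)c1C=O | intermediate
18 | 2-(benzyloxy)-4-methoxy-6-pentylbenzaldehyde | CCCCCc1cc(OC)cc(OCc2ccccc2)c1C=O | intermediate
19 | 2-(benzyloxy)-4-methoxy-6-pentylbenzoic acid | CCCCCc1cc(OC)cc(OCc2ccccc2)c1C(=O)O | intermediate
20 | 2-(benzyloxy)-4-methoxy-6-pentylbenzoic trifluoroacetic anhydride | CCCCCc1cc(OC)cc(OCc2ccccc2)c1C(=O)OC(=O)C(F)(F)F | intermediate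
21 | benzyl 4-{[2-(benzyloxy)-4-methoxy-6-pentylbenzoyl]oxy}-2-methoxy-6-propylbenzoate | CCCCCc1cc(OC)cc(OCc2ccccc2)c1C(=O)Oc1cc(CCC)c(C(=O)OCc2ccccc2)c(OC)c1 | intermediate
22 | 4-[(2-hydroxy-4-methoxy-6-pentylbenzoyl)oxy]-2-methoxy-6-propylbenzoic acid | CCCCCc1cc(OC)cc(O)c1C(=O)Oc1cc(CCC)c(C(=O)O)c(OC)c1 | target

Total step count: 11 (step 2 is the preparation of a reagent).
Longest linear sequence: 6 steps (steps 1, 3, 4, 5, 10, 11 from compound 1; equally steps 6 to 11 from compound 14).

Steps most likely to fail

Step 3. The one-flask sequence could be eroded by metalation at a C–H next to the silyl ether, by addition of the aryllithiums 7 or 9 to the aryne (biaryl formation), or by addition of the alkyllithium to the proximal aryne carbon. The fallback sets out from 3 and comes back at 10 and hence 11. Compound 3 would be metalated with s-BuLi in THF and held at −78 °C, where 7 should not lose lithium fluoride. A cold carbon dioxide quench and acidification would give 2-fluoro-6-methoxy-4-(triisopropylsilyloxy)benzoic acid F1, on which the site of metalation can be checked. F1 would then be treated with an excess of 5 in THF (−78 °C to 0 °C). The first equivalent forms lithium 2-fluoro-6-methoxy-4-(triisopropylsilyloxy)benzoate F2, the salt that also arises in the carbon dioxide quench. Further 5 should displace the ortho fluoride by carboxylate-directed nucleophilic aromatic substitution (addition–elimination), fluoride being a better leaving group than methoxide, to give 10 and, after acidification, 11. This is the known ipso-substitution of ortho-fluorobenzoic acids by organolithium reagents; no aryne is involved and the two bonds are made in separate operations.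

Step 10. Acyl transfer from the doubly ortho-substituted acyl donor could be sluggish, with competing trifluoroacetylation of the phenol or acid-promoted loss of the benzyl ether. The fallback sets out from 19 and 13 and comes back at 21. Compound 19 would be converted under neutral conditions with 1-chloro-N,N,2-trimethylprop-1-en-1-amine in CH2Cl2 into 2-(benzyloxy)-4-methoxy-6-pentylbenzoyl chloride F3. Compound 13 would be deprotonated with NaH in THF to sodium 4-[(benzyloxy)carbonyl]-3-methoxy-5-propylphenolate F4. Combining F3 and F4 at 0 °C to rt, an acylation of a preformed phenoxide by an acyl chloride, should give 21 under basic, acid-free conditions.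

Step 7. The two phenols could be discriminated incompletely, leading to double methylation or methylation at the C2 oxygen. The fallback sets out from 16 and comes back at 17. Compound 16 would be methylated exhaustively (MeI in excess, K2CO3, DMF, 60 °C) to 2,4-dimethoxy-6-pentylbenzaldehyde F5. The methyl ether ortho to the formyl group would then be cleaved with BCl3 (CH2Cl2, −78 °C to 0 °C), which chelates between the carbonyl oxygen and the C2 oxygen and should give 2-[(dichloroboranyl)oxy]-4-methoxy-6-pentylbenzaldehyde F6. Aqueous work-up hydrolyses F6 to 17. Chelation-controlled demethylation of an aryl methyl ether beside a carbonyl group is known chemistry and moves the selectivity from alkylation to dealkylation.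

Further compounds
F1 | step 3 | 2-fluoro-6-methoxy-4-(triisopropylsilyloxy)benzoic acid | COc1cc(O[Si](C(C)C)(C(C)C)C(C)C)cc(F)c1C(=O)O
F2 | step 3 | lithium 2-fluoro-6-methoxy-4-(triisopropylsilyloxy)benzoate | COc1cc(O[Si](C(C)C)(C(C)C)C(C)C)cc(F)c1C(=O)[O-].[Li+]
F3 | step 10 | 2-(benzyloxy)-4-methoxy-6-pentylbenzoyl chloride | CCCCCc1cc(OC)cc(OCc2ccccc2)c1C(=O)Cl
F4 | step 10 | sodium 4-[(benzyloxy)carbonyl]-3-methoxy-5-propylphenolate | CCCc1cc([O-])cc(OC)c1C(=O)OCc1ccccc1.[Na+]
F5 | step 7 | 2,4-dimethoxy-6-pentylbenzaldehyde | CCCCCc1cc(OC)cc(OC)c1C=O
F6 | step 7 | 2-[(dichloroboranyl)oxy]-4-methoxy-6-pentylbenzaldehyde | CCCCCc1cc(OC)cc(OB(Cl)Cl)c1C=O
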